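Start from the end. A single-handed free catalyst turns each substrate, with the partner, into its own product, while a racemization catalyst exchanges the two substrates. You want the state of the flask at 8.0 h.

the same everywhere: free catalyst 1 mol%; racemization catalyst 0.2 mol%
- west: left-handed substrate 30 mM; right-handed substrate 30 mM; partner 4 equiv; run made earlier
- flask: left-handed substrate 20 mM; right-handed substrate 20 mM; partner 4.00 equiv; time 8.0 h

west run (percent of the left-handed substrate and right-handed substrate together charged)

| time / h | left-handed product / % | right-handed product / % |
|---|---|---|
| 0.200 | 40.7 | 0 |
| 0.333 | 46.4 | 0.8 |
| 0.667 | 50.9 | 1.1 |
| 1.33 | 52.7 | 3.0 |
| 2.50 | 54.1 | 5.1 |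

(standard deviation of a reading: 0.5 percentage points)

- free catalyst is single-handed; left-handed substrate and right-handed substrate are mirror images of each other, charged as a racemate, each of them at the stated concentration
- the numbers in the tables scatter with a standard deviation of 0.5 percentage points
- an excess is below zero if the other one leads
- no earlier run changes the charge of free catalyst; that part of a forecast is a guess
- no earlier run changes the charge of racemization catalyst; that part of a forecast is a guess

- left-handed product and right-handed product together, in percent of the left-handed substrate and right-handed substrate charged together, at 8.0 h
- excess of left-handed product over right-handed product in the product at 8.0 h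
- whether the exchange between left-handed substrate and right-handed substrate keeps pace with the reaction: how far the product's excess at 8.0 h gets from its value without exchange to its value with instant exchange (above 80% keeps pace, below 20% hardly takes part, else lags behind)

Climb down the west run's ladder of rates, fastest first, taking each substrate as starting at 0.5 of the charge. By 0.200 h, 40.7% of the charge is left-handed product, so:

fast constant = ln(start / what is left) / time = 8.41 /h

The middle rung is exchange, seen as left-handed product creeping past the start value. It gains 1.8 percentage points in 0.663 h, then 1.4 points in 1.17 h. The creep is slower, though the scatter is large, so I let it stop near the last west reading.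

The bottom rung is right-handed product, which grows in the west run by:

(5.1% − 0.8%) / (2.50 h − 0.333 h) / 0.5 = 0.0397 /h

Partner and free catalyst both fall with the substrate charge in this flask. Taking each rate as proportional to both, which is a guess, gives 3.74 /h and 0.0176 /h. This second value is the leak, the fraction of right-handed substrate becoming right-handed product per hour. The half-lives in this flask are 0.185 h and 39.3 h, so the first is far shorter than the time allowed and the second is longer.

My reckoning for this flask:

right-handed product = 0.5 × (1 − exp(−leak × time)) = 6.58%

y = 54.1% + 6.58% = 60.7%

excess = 78.3%; without exchange 76.7%

The selectivity factor 212 gives 99.1% with instant exchange. The share of the way is then 7.04%, below 20%, so exchange hardly takes part.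

The forecast says 66%, 76% and lags behind, with the remark that “exchange is slow”, and it differs from my reckoning on y and on pace.

The flask gives 60.2%, an excess of 75.5%, and exchange that hardly takes part, at 9.8% of the way.

    partner + free catalyst + left-handed substrate → free catalyst + left-handed product (k = 2.60 × 10⁵ /M²/h)
    partner + free catalyst + right-handed substrate → free catalyst + right-handed product (k = 1800 /M²/h)
    left-handed substrate + racemization catalyst ⇌ right-handed substrate + racemization catalyst, rate k3*[racemization catalyst]*[left-handed substrate] forward; the back reaction follows from the equilibrium constant (k = 1800 /M/h)
    racemization catalyst → spent catalyst (k = 0.690 /h)
    2 racemization catalyst ⇌ resting dimer (K = 3.60 × 10⁵ /M, k = 9400 /M/h)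

The excess of 75.5% in this flask stands where it does through two things acting together, the time allowed and the falling level of partner. Left until 80.0 h, this flask comes down to 20.1%, and with partner held at its charge it reads 68.7% at 8.0 h. Right-handed product in this flask reads 7.38%, where the leak gave 6.58%. For the neighbour flask with 4 mol% of free catalyst, the leak scaled with that charge is 0.0706 /h, which reckons 21.6% of right-handed product, and that neighbour flask holds 22.0%.

The data are calculated on assumed constants.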